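**Plan**

- Retrosynthesis: the nonadecenyl chain is cut at the CH2–CH2 bond next to the ring and, in the same operation, at the ring C3–CH2 bond. This gives 2,5-dihydroxy-1,4-benzoquinone, formaldehyde and an (E)-octadec-13-enyl radical equivalent. The C18 unit is then cut at C12–C13 into 12-bromododec-1-ene and hex-1-yne.
- Enabling feature: C3–H of the quinone ring sits between the C2 enol O–H and the C4 carbonyl (a vinylogous acid). It condenses with formaldehyde to an exocyclic methylene trione (ortho-quinone methide) whose CH2 terminus is a strong radical acceptor and whose adduct radical is oxygen-centred.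
- Forward: acetylide alkylation, trans reduction of the alkyne, terminal hydroboration with catecholborane, then a three-component coupling that installs the ring CH2 and joins it to the chain. The quinone ring is bought, not built, and needs no protecting group or redox adjustment.
- Stereochemistry: the E-alkene comes from the dissolving-metal reduction of the alkyne and is carried through unchanged.

Key step: step 4

Remark: the target has no stereocentre, so the only stereochemical element to control is the (E)-C14=C15 double bond; "single enantiomer" is read as that single geometric isomer.

Step 1
Reactants: 1 hex-1-yne; 2 12-bromododec-1-ene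
Product: 4 octadec-1-en-13-yne, via hex-1-ynyllithium 3 (not isolated)
Conditions: n-BuLi, THF, −78 to 0 °C; then 2, DMPU, 0 °C to rt
Reagents that add atoms: none
Why: The lithium acetylide displaces the primary bromide in an SN2 acetylide alkylation (DMPU raises its reactivity), the remote terminal alkene is inert, and no stereocentre is formed.

Step 2
Reactants: 4 octadec-1-en-13-yne
Product: 5 (13E)-octadeca-1,13-diene
Conditions: Na, NH3(l), THF, −33 °C
Reagents that add atoms: none
Why: Dissolving-metal (Birch-type) reduction of the dialkyl alkyne passes through the radical anion and the more stable trans-vinyl anion, so protonation should give the E-alkene, while the isolated terminal alkene is not reduced.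

Step 3
Reactants: 5 (13E)-octadeca-1,13-diene
Product: 6 2-[(13E)-octadec-13-en-1-yl]-1,3,2-benzodioxaborole
Conditions: catecholborane (1.0 equiv), RhCl(PPh3)3 (1 mol%), THF, 0 °C to rt; volatiles removed, used crude
Reagents that add atoms: catecholborane, B1Oc2ccccc2O1
Why: Rhodium-catalysed hydroboration with catecholborane is anti-Markovnikov and strongly favours a monosubstituted over a 1,2-disubstituted alkene, so boron should go only to C1 and the E-alkene should stay untouched; no stereocentre is formed.

Step 4
Reactants: 7 2,5-dihydroxy-1,4-benzoquinone; 8 formaldehyde (as paraformaldehyde); 6 2-[(13E)-octadec-13-en-1-yl]-1,3,2-benzodioxaborole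
Product: 11 2,5-dihydroxy-3-[(14E)-nonadec-14-en-1-yl]cyclohexa-2,5-diene-1,4-dione, via ortho-quinone methide 9 (not isolated), via catechol borate ester 10 (not isolated)
Conditions: 7 (4 equiv), (CH2O)n (1.3 equiv), 1,4-dioxane, 70 °C; 6 added over 4 h under a slow air bleed; 1 M HCl work-up in air
Reagents that add atoms: none
Why: Proposed new method: C3–H of 7 is the carbon of a vinylogous acid (C2 enol O–H conjugated through C3 to the C4 carbonyl), so it should condense with formaldehyde under the substrate's own acidity to the 3-methylene trione 9, the ortho-quinone methide that hydride donors are known to intercept in Knoevenagel/transfer-hydrogenation reductive alkylations of 2-hydroxyquinones. A trace of air starts a radical chain in which the primary (E)-octadec-13-enyl radical released from 6 adds to the unsubstituted exocyclic CH2 of 9 and so forms the CH2–CH2 bond between the chain and the ring-bound methylene. The adduct radical is delocalised over the C2–C3–C4 dicarbonyl unit and reacts at oxygen with the Lewis-acidic boron of 6 (homolytic substitution), which gives borate 10 and releases the next alkyl radical; water from the condensation and the acidic work-up hydrolyse 10 to 11. The closest known reaction type is the radical conjugate addition of B-alkylcatecholboranes and trialkylboranes to enones, to quinones and to 2-methylene ketones generated in situ from Mannich bases. No ring is closed and no stereocentre is formed, and the remote E-alkene is not touched because a primary alkyl radical does not add to an unactivated 1,2-dialkyl alkene at a competitive rate. The step needs attack at the exocyclic CH2 in preference to the ring C–H positions and one alkylation per ring: the nucleophilic radical prefers the unhindered methylene terminus activated by two carbonyl groups over the electron-rich enol carbons C3/C6 of 7, and the excess of 7 keeps the free C6–H of 11 from competing for formaldehyde.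

**Compound list**

1 | hex-1-yne | CCCCC#C | starting material
2 | 12-bromododec-1-ene | C=CCCCCCCCCCCBr | starting material
3 | hex-1-ynyllithium | CCCCC#C[Li] | intermediate
4 | octadec-1-en-13-yne | CCCCC#CCCCCCCCCCCC=C | intermediate
5 | (13E)-octadeca-1,13-diene | CCCC/C=C/CCCCCCCCCCC=C | intermediate
6 | 2-[(13E)-octadec-13-en-1-yl]-1,3,2-benzodioxaborole | CCCC/C=C/CCCCCCCCCCCCB1Oc2ccccc2O1 | intermediate
7 | 2,5-dihydroxy-1,4-benzoquinone | O=C1C=C(O)C(=O)C=C1O | starting material
8 | formaldehyde (used as paraformaldehyde) | C=O | starting material
9 | 5-hydroxy-3-methylidenecyclohex-5-ene-1,2,4-trione (ortho-quinone methide) | C=C1C(=O)C(=O)C=C(O)C1=O | intermediate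
10 | 2-(1,3,2-benzodioxaborol-2-yloxy)-5-hydroxy-3-[(14E)-nonadec-14-en-1-yl]cyclohexa-2,5-diene-1,4-dione (drawn as the 2-O-boryl tautomer) | CCCC/C=C/CCCCCCCCCCCCCC1=C(OB2Oc3ccccc3O2)C(=O)C=C(O)C1=O | intermediate
11 | 2,5-dihydroxy-3-[(14E)-nonadec-14-en-1-yl]cyclohexa-2,5-diene-1,4-dione | CCCC/C=C/CCCCCCCCCCCCCC1=C(O)C(=O)C=C(O)C1=O | target

**Totals and risks**

Total step count: 4. Longest linear sequence: 4 steps (1 + 2 → 4 → 5 → 6 → 11).

Steps most likely to fail:

Step 4 (proposed new method). The radical chain may be outrun in three ways: Michael addition of a second molecule of 7 to 9 (methylene-bridged dimerisation), direct radical attack on a ring C–H of 7 (coupling without the CH2 unit), or hydrogen transfer from O–H donors to the alkyl radical before it finds 9. The fallback sets out from 5 and comes back at 11, using established reaction types and forming the ring–CH2 bond instead. Linear-selective hydroformylation of the terminal alkene of 5 (Rh(acac)(CO)2, Xantphos, CO/H2, toluene, 80 °C) should give (14E)-nonadec-14-enal F1. The known three-component reductive alkylation of 7 with F1 and Hantzsch ester (L-proline cat., CH2Cl2, rt; Knoevenagel condensation followed by conjugate hydride transfer) should then give 11.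

Step 3. Chemoselectivity may be lost through hydroboration of the internal alkene, formation of the branched boronate, or rhodium-hydride migration of a double bond, and the hydrolytically labile product cannot be purified before the key step. The fallback sets out from 5 and comes back at 6 through an isolable boronic ester. Iridium-catalysed hydroboration with pinacolborane ([Ir(cod)Cl]2, dppm, CH2Cl2, rt) should give 4,4,5,5-tetramethyl-2-[(13E)-octadec-13-en-1-yl]-1,3,2-dioxaborolane F2, which can be chromatographed. Oxidative removal of the pinacol (NaIO4, NH4OAc, acetone/H2O) should give [(13E)-octadec-13-en-1-yl]boronic acid F3. Condensation with catechol (toluene, azeotropic removal of water) should then give 6.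

Step 2. The reduction may stop short because the C18 hydrocarbon is poorly soluble in liquid ammonia, and the amide formed may cause migration of the terminal double bond. The fallback sets out from 4 and comes back at 5 by a formal trans-hydrogenation in an organic solvent. Ruthenium-catalysed trans-hydrosilylation of the alkyne ([Cp*Ru(MeCN)3]PF6 cat., (EtO)3SiH, CH2Cl2, 0 °C to rt), which leaves the terminal alkene alone, should give the two regioisomeric vinylsilanes triethoxy[(13Z)-octadeca-1,13-dien-13-yl]silane F4 and triethoxy[(13Z)-octadeca-1,13-dien-14-yl]silane F5. Protodesilylation with retention (TBAF, CuI, THF, rt) should convert both into 5.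

Further compounds
F1 | step 4 | (14E)-nonadec-14-enal | CCCC/C=C/CCCCCCCCCCCCC=O
F2 | step 3 | 4,4,5,5-tetramethyl-2-[(13E)-octadec-13-en-1-yl]-1,3,2-dioxaborolane | CCCC/C=C/CCCCCCCCCCCCB1OC(C)(C)C(C)(C)O1
F3 | step 3 | [(13E)-octadec-13-en-1-yl]boronic acid | CCCC/C=C/CCCCCCCCCCCCB(O)O
F4 | step 2 | triethoxy[(13Z)-octadeca-1,13-dien-13-yl]silane | C=CCCCCCCCCCC/C(=C/CCCC)[Si](OCC)(OCC)OCC
F5 | step 2 | triethoxy[(13Z)-octadeca-1,13-dien-14-yl]silane | C=CCCCCCCCCCC/C=C(/CCCC)[Si](OCC)(OCC)OCC
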